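Ring C is closed last, at the C9–C11 bond. The seven-membered periphery of the bicyclo[3.2.1]octane (C8–C9–C11–C12–C15–C16–C14, rings C and D without the C13 bridge) is the [4+3] adduct of a 1,4-diketone (C9 and C16 carbonyls) and a 2-methylenepropane-1,3-diyl unit (C11, C12, C15 and the future C12 methyl). The diketone comes from (S)-carvone (ring B, C4) and an (S)-lactate-derived tetronate, joined at C8–C14 by a Claisen rearrangement. After allylation at C16, samarium diiodide closes the ring by Barbier addition of the allylic chloride to the C9 ketone. Radical deoxygenation at C9 and a hydrogen-atom-transfer enyne cyclization complete rings C and D.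

Key step: step 17

Remark on numbering: ring A is the ε-lactone O–C3(=O)–C2=C1–C10–C5–C4(CH3)2; ring B is C5–C6–C7–C8–C9–C10; ring C is C8–C9–C11–C12–C13–C14; ring D is C12–C13–C14–C16–C15; the γ-lactone is C14–C18(=O)–O–C17(H)(CH3)–C16(OH); C19 is the exocyclic methylene carbon on C13. β is the face of ring B that carries the C8 and C10 methyl groups, α the opposite face. Compounds 1–8 are named as carvone derivatives with carvone locants.

Assumption: the configuration of the C9 carbinol centre in 23 and 24 and of the selenium-bearing C2 in 29 and 30 has no consequence for the route. For 23 and 24 the epimer expected from attack on the α face is drawn; 29 and 30 are drawn without a C2 descriptor. (S)-Carvone, ethyl (S)-lactate and all reagents named are taken as commercially available.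

Step 1
Reactants: 1 (S)-(+)-carvone
Product: 3 (5S,6R)-6-methylcarvone, via lithium dienolate 2 (not isolated)
Conditions: LiN(i-Pr)2, THF, −78 °C; then MeI, −78 to 0 °C
Reagents that add atoms: iodomethane CI
Why: Kinetic deprotonation of the α′-methylene and C-methylation of the enolate (ketone enolate alkylation) should give the 6-methyl ketone, mainly trans, and this centre is re-enolized in step 2 so its configuration is immaterial.

Step 2
Reactants: 3 (5S,6R)-6-methylcarvone
Product: 5 6-allyl-6-methylcarvone, via lithium enolate 4 (not isolated)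
Conditions: LiN(i-Pr)2, THF, −78 °C; then allyl bromide, DMPU, −78 °C to rt
Reagents that add atoms: allyl bromide C=CCBr
Why: A second enolate alkylation on the tetrasubstituted enolate should bring the allyl group in anti to the neighbouring isopropenyl group, which fixes the C10 quaternary centre with its methyl cis to the C5 substituent.

Step 3
Reactants: 5 6-allyl-6-methylcarvone
Product: 7 6-(3-hydroxypropyl)-6-methylcarvone, via alkyldisiamylborane 6 (not isolated)
Conditions: bis(3-methylbutan-2-yl)borane, THF, 0 °C; then 30% H2O2, aq. NaOAc, 0 °C to rt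
Reagents that add atoms: hydrogen peroxide OO
Why: Anti-Markovnikov hydroboration–oxidation with the bulky dialkylborane should select the monosubstituted allyl alkene over the 1,1-disubstituted isopropenyl and the electron-poor enone alkenes and give the primary alcohol at C3.

Step 4
Reactants: 7 6-(3-hydroxypropyl)-6-methylcarvone
Product: 8 6-(2-carboxyethyl)-6-methylcarvone
Conditions: 2,2,6,6-tetramethylpiperidine-1-oxyl (cat.), PhI(OAc)2, MeCN/H2O, rt
Reagents that add atoms: water O
Why: Oxoammonium-mediated alcohol oxidation in wet acetonitrile should take the primary alcohol through the aldehyde hydrate to the carboxylic acid without touching the alkenes.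

Step 5
Reactants: 8 6-(2-carboxyethyl)-6-methylcarvone
Product: 9 ring A lactone ring B enone
Conditions: CF3SO3H (10 mol%), CH2Cl2, 0 °C to rt
Reagents that add atoms: none
Why: Acid-catalysed Markovnikov addition of the carboxylic acid to the isopropenyl group (alkene hydroacyloxylation through the tertiary C4 cation) should close the trans-fused ε-lactone because both arms are equatorial on ring B.

Step 6
Reactants: 9 ring A lactone ring B enone
Product: 11 6α-hydroxy enone, via silyl dienol ether 10 (not isolated)
Conditions: Me3SiOTf, Et3N, CH2Cl2, 0 °C; then mCPBA, NaHCO3, CH2Cl2, −30 °C; aq. citric acid work-up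
Reagents that add atoms: 3-chloroperbenzoic acid OOC(=O)c1cccc(Cl)c1
Why: With no α′ hydrogen left, enolization gives the extended silyl dienol ether, and peracid oxidation of its γ,δ-alkene (vinylogous Rubottom oxidation) should place the C6 hydroxyl on the α face, anti to the pseudoaxial C10 methyl.

Step 7
Reactants: 12 ethyl (S)-lactate
Product: 13 ethyl (S)-2-acetoxypropanoate
Conditions: acetyl chloride, pyridine, CH2Cl2, 0 °C
Reagents that add atoms: acetyl chloride CC(Cl)=O
Why: O-Acylation of the secondary alcohol (esterification) leaves the stereocentre untouched.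

Step 8
Reactants: 13 ethyl (S)-2-acetoxypropanoate
Product: 14 (S)-5-methyltetronic acid
Conditions: LiN(SiMe3)2 (2.2 equiv), THF, −78 °C; then 1 M HCl
Reagents that add atoms: none
Why: The acetate enolate attacks the ethyl ester intramolecularly (Dieckmann-type Claisen condensation) at low temperature, which should give the tetronic acid without loss of configuration at C17.

Step 9
Reactants: 14 (S)-5-methyltetronic acid
Product: 15 (S)-4-bromo-5-methylfuran-2(5H)-one
Conditions: oxalyl bromide, HCONMe2 (cat.), CH2Cl2, 0 °C to rt
Reagents that add atoms: oxalyl bromide O=C(Br)C(Br)=O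
Why: Vilsmeier-type deoxybromination converts the vinylogous acid into the vinylogous acid bromide.

Step 10
Reactants: 11 6α-hydroxy enone; 15 (S)-4-bromo-5-methylfuran-2(5H)-one
Product: 16 6α-O-tetronate ether
Conditions: 1,4-diazabicyclo[2.2.2]octane (cat.), K2CO3, MeCN, rt
Reagents that add atoms: none
Why: Amine-catalysed addition–elimination of the C6 hydroxyl at C16 of the β-bromobutenolide (nucleophilic vinylic substitution) should give the tetronate ether with retention at C6, since the C6–O bond is never broken.

Step 11
Reactants: 16 6α-O-tetronate ether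
Product: 17 C14 iodide of the tetronate ether
Conditions: N-iodosuccinimide, CF3CO2H (cat.), MeCN, rt
Reagents that add atoms: N-iodosuccinimide O=C1CCC(=O)N1I
Why: Electrophilic iodination occurs at C14, the nucleophilic α-carbon of the vinylogous ester, while the enone alkene is electron-poor.

Step 12
Reactants: 17 C14 iodide of the tetronate ether
Product: 18 C14 (trimethylsilyl)ethynyl tetronate ether
Conditions: ethynyltrimethylsilane, PdCl2(PPh3)2 (cat.), CuI (cat.), Et3N, THF, rt
Reagents that add atoms: ethynyltrimethylsilane C#C[Si](C)(C)C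
Why: Sonogashira coupling of the alkenyl iodide installs the C13–C19 unit at C14.

Step 13
Reactants: 18 C14 (trimethylsilyl)ethynyl tetronate ether
Product: 19 C8-linked 3-alkynylfuran-2,4-dione with C6=C7
Conditions: o-xylene, 145 °C, sealed tube
Reagents that add atoms: none
Why: Thermal [3,3]-sigmatropic Claisen rearrangement of the allyl vinyl ether C14=C16–O–C6–C7=C8 should form the C8–C14 bond suprafacially on the α face (from the C6α oxygen) and on the tetronate face anti to the C17 methyl, which sets both quaternary centres.

Step 14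
Reactants: 19 C8-linked 3-alkynylfuran-2,4-dione with C6=C7
Product: 20 saturated 1,4-diketone (C9 and C16 carbonyls)
Conditions: 2-nitrobenzenesulfonylhydrazide, Et3N, CH2Cl2, rt
Reagents that add atoms: none
Why: Diimide generated in the flask reduces the cis-disubstituted C6=C7 alkene by concerted syn hydrogen transfer, while the hindered silylalkyne and the carbonyl groups should not react.

Step 15
Reactants: 20 saturated 1,4-diketone (C9 and C16 carbonyls)
Product: 21 C16 tertiary alcohol with 2-(chloromethyl)allyl group
Conditions: 2-(chloromethyl)-3-(trimethylsilyl)prop-1-ene, TiCl4, CH2Cl2, −78 °C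
Reagents that add atoms: 2-(chloromethyl)-3-(trimethylsilyl)prop-1-ene C=C(CCl)C[Si](C)(C)C
Why: Lewis acid-promoted Hosomi–Sakurai allylation should occur only at the C16 ketone (the C9 ketone lies between two quaternary carbons) and on the face anti to the bulky C8 substituent, which places C15 cis to the alkynyl group.

Step 16
Reactants: 21 C16 tertiary alcohol with 2-(chloromethyl)allyl group
Product: 22 C16 trimethylsilyl ether
Conditions: Me3SiOTf, 2,6-lutidine, CH2Cl2, −78 to 0 °C
Reagents that add atoms: trimethylsilyl trifluoromethanesulfonate C[Si](C)(C)OS(=O)(=O)C(F)(F)F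
Why: Silylation of the tertiary alcohol (silyl ether protection) removes the only acidic proton before the organosamarium step.

Step 17
Reactants: 22 C16 trimethylsilyl ether
Product: 24 C9 methyl oxalate of the cycloheptane, via diiodosamarium alkoxide 23 (not isolated)
Conditions: SmI2 (2.5 equiv), (Me2N)3PO, THF, −20 °C to rt; then methyl chlorooxoacetate, −78 to 0 °C
Reagents that add atoms: methyl chlorooxoacetate COC(=O)C(Cl)=O
Why: SmI2 reduces the allylic chloride by two single-electron transfers to an allylsamarium species, which adds to the C9 carbonyl to give samarium alkoxide 23, trapped in the same flask as the methyl oxalate. The closest known reaction type is the SmI2-promoted intramolecular Barbier cyclization of halo ketones, used as the second stage of annulations with 2-methylenepropane-1,3-diyl conjunctive reagents. The seven-membered carbocycle C8–C9–C11–C12–C15–C16–C14 closes by 7-exo-trig attack on the carbonyl carbon, and both termini of the symmetrical allyl unit lead to the same product, so no regiochemical issue arises. The new C9 carbinol centre should form by approach anti to the axial C8 and C10 methyl groups, but its configuration is irrelevant because C9 becomes a radical in step 18. The step needs chemoselectivity for the ketone over the two lactones and over protonation; this is secured by C9 being the only ketone left, by the lower reactivity of esters toward allylsamarium reagents and by the silyl cap on the C16 oxygen.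

Step 18
Reactants: 24 C9 methyl oxalate of the cycloheptane
Product: 25 9-deoxy cycloheptane with 9α-H
Conditions: Bu3SnH, 2,2′-azobis(2-methylpropanenitrile) (cat.), toluene, 110 °C
Reagents that add atoms: none
Why: Stannyl radical addition to the oxalate and β-scission (Barton–McCombie-type deoxygenation of a tertiary methyl oxalate) gives the planar C9 radical, which should take hydrogen from Bu3SnH on the α face because the β face is shielded by the axial C8 and C10 methyl groups, so that C11 becomes equatorial.

Step 19
Reactants: 25 9-deoxy cycloheptane with 9α-H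
Product: 26 enyne alcohol (C14 ethynyl, C16 hydroxyl, C12 methylene)
Conditions: Bu4NF, AcOH, THF, 0 °C to rt
Reagents that add atoms: none
Why: Fluoride cleaves both the alkynyl C–Si and the tertiary O–Si bond (desilylation), and the acetic acid buffer keeps the lactones away from free alkoxide.

Step 20
Reactants: 26 enyne alcohol (C14 ethynyl, C16 hydroxyl, C12 methylene)
Product: 27 1,2-dihydro derivative of the target
Conditions: Fe(acac)3 (0.3 equiv), PhSiH3, EtOH, 60 °C
Reagents that add atoms: none
Why: Hydrogen atom transfer from the iron hydride to the 1,1-disubstituted C12 methylene (Mukaiyama-type HAT radical cyclization) creates the C12 methyl and a tertiary radical that closes by transannular 5-exo-dig attack on the ethynyl group, the vinyl radical then takes hydrogen to give the C13 methylene, and C12 can only form with the bridge on the alkyne-bearing face.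

Step 21
Reactants: 27 1,2-dihydro derivative of the target
Product: 31 target, via dilithium enolate alkoxide 28 (not isolated), via 2-phenylselanyl lactone 29 (not isolated), via selenoxide 30 (not isolated)
Conditions: LiN(i-Pr)2 (2.5 equiv), THF, −78 °C; PhSeBr; then 30% H2O2, pyridine, CH2Cl2, 0 °C to rt
Reagents that add atoms: none
Why: α-Selenenylation of the ε-lactone enolate and oxidation to the selenoxide is followed by syn elimination toward C1 (selenoxide elimination), which can only give the endocyclic cis C1=C2 enoate.

Compound list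
1 | (S)-(+)-carvone | CC1=CC[C@@H](CC1=O)C(C)=C | starting material
2 | lithium dienolate of carvone (O–Li on C1, C1=C6) | CC1=CC[C@H](C(C)=C)C=C1O[Li] | intermediate
3 | (5S,6R)-6-methylcarvone (methyl trans to isopropenyl) | CC1=CC[C@H](C(C)=C)[C@@H](C)C1=O | intermediate
4 | lithium enolate of 6-methylcarvone (O–Li on C1, C1=C6) | CC1=CC[C@H](C(C)=C)C(C)=C1O[Li] | intermediate
5 | 6-allyl-6-methylcarvone (allyl trans to isopropenyl) | CC1=CC[C@H](C(C)=C)[C@@](C)(CC=C)C1=O | intermediate
6 | alkyldisiamylborane from 5 (boron on the terminal allyl carbon) | CC1=CC[C@H](C(C)=C)[C@@](C)(CCCB(C(C)C(C)C)C(C)C(C)C)C1=O | intermediate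
7 | 6-(3-hydroxypropyl)-6-methylcarvone | CC1=CC[C@H](C(C)=C)[C@@](C)(CCCO)C1=O | intermediate
8 | 6-(2-carboxyethyl)-6-methylcarvone | CC1=CC[C@H](C(C)=C)[C@@](C)(CCC(O)=O)C1=O | intermediate
9 | ring A ε-lactone trans-fused to ring B enone (C9 ketone, C7=C8, 8-methyl, 10β-methyl, 5α-H) | O=C1C(C)=CC[C@H]2[C@@]1(C)CCC(=O)OC2(C)C | intermediate
10 | trimethylsilyl dienol ether of 9 (C9–OSiMe3, C8=C9, C6=C7) | C[Si](C)(C)OC1=C(C)C=C[C@H]2[C@@]1(C)CCC(=O)OC2(C)C | intermediate
11 | 6α-hydroxy enone (hydroxyl trans to the C5–C4 bond) | O=C1C(C)=C[C@@H](O)[C@H]2[C@@]1(C)CCC(=O)OC2(C)C | intermediate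
12 | ethyl (S)-lactate | CCOC(=O)[C@H](C)O | starting material
13 | ethyl (S)-2-acetoxypropanoate | CCOC(=O)[C@H](C)OC(C)=O | intermediate
14 | (S)-5-methyltetronic acid | C[C@@H]1OC(=O)C=C1O | intermediate
15 | (S)-4-bromo-5-methylfuran-2(5H)-one | C[C@@H]1OC(=O)C=C1Br | intermediate
16 | 6α-O-tetronate ether: enone 11 etherified at O6 with C16 of the (S)-5-methylfuran-2(5H)-one | O=C1C(C)=C[C@@H](OC3=CC(=O)O[C@H]3C)[C@H]2[C@@]1(C)CCC(=O)OC2(C)C | intermediate
17 | C14 iodide of tetronate ether 16 | O=C1C(C)=C[C@@H](OC3=C(I)C(=O)O[C@H]3C)[C@H]2[C@@]1(C)CCC(=O)OC2(C)C | intermediate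
18 | C14 (trimethylsilyl)ethynyl tetronate ether | O=C1C(C)=C[C@@H](OC3=C(C#C[Si](C)(C)C)C(=O)O[C@H]3C)[C@H]2[C@@]1(C)CCC(=O)OC2(C)C | intermediate
19 | Claisen product: 3-alkynyl-5-methylfuran-2,4-dione bonded through C14 to C8 (8β-methyl, C6=C7, C9 ketone) | C[C@]1([C@]2(C#C[Si](C)(C)C)C(=O)O[C@@H](C)C2=O)C=C[C@H]3[C@@](C)(CCC(=O)OC3(C)C)C1=O | intermediate
20 | 6,7-dihydro derivative of 19 (1,4-diketone, C9 and C16 carbonyls) | C[C@]1([C@]2(C#C[Si](C)(C)C)C(=O)O[C@@H](C)C2=O)CC[C@H]3[C@@](C)(CCC(=O)OC3(C)C)C1=O | intermediate
21 | C16 tertiary alcohol with 2-(chloromethyl)allyl group cis to the alkynyl group | C[C@]1([C@]2(C#C[Si](C)(C)C)C(=O)O[C@@H](C)[C@@]2(O)CC(=C)CCl)CC[C@H]3[C@@](C)(CCC(=O)OC3(C)C)C1=O | intermediate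
22 | C16 trimethylsilyl ether of 21 | C[C@]1([C@]2(C#C[Si](C)(C)C)C(=O)O[C@@H](C)[C@@]2(O[Si](C)(C)C)CC(=C)CCl)CC[C@H]3[C@@](C)(CCC(=O)OC3(C)C)C1=O | intermediate
23 | C9 diiodosamarium alkoxide of the cycloheptane (ring C8–C9–C11–C12–C15–C16–C14, methylene on C12) | C[C@]12[C@]3(C#C[Si](C)(C)C)C(=O)O[C@@H](C)[C@@]3(O[Si](C)(C)C)CC(=C)C[C@]2(O[Sm](I)I)[C@]4(C)CCC(=O)OC(C)(C)[C@H]4CC1 | intermediate
24 | C9 methyl oxalate of the cycloheptane | C[C@]12[C@]3(C#C[Si](C)(C)C)C(=O)O[C@@H](C)[C@@]3(O[Si](C)(C)C)CC(=C)C[C@]2(OC(=O)C(=O)OC)[C@]4(C)CCC(=O)OC(C)(C)[C@H]4CC1 | intermediate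
25 | 9-deoxy cycloheptane (9α-H, C11 β) | C[C@]12[C@]3(C#C[Si](C)(C)C)C(=O)O[C@@H](C)[C@@]3(O[Si](C)(C)C)CC(=C)C[C@H]2[C@]4(C)CCC(=O)OC(C)(C)[C@H]4CC1 | intermediate
26 | enyne alcohol (C14 ethynyl, C16 hydroxyl, C12 methylene) | C[C@]12[C@]3(C#C)C(=O)O[C@@H](C)[C@@]3(O)CC(=C)C[C@H]2[C@]4(C)CCC(=O)OC(C)(C)[C@H]4CC1 | intermediate
27 | 1,2-dihydro derivative of the target | C=C1[C@@]2(C)C[C@H]3[C@]4(C)CCC(=O)OC(C)(C)[C@H]4CC[C@]3(C)[C@@]13C(=O)O[C@@H](C)[C@@]3(O)C2 | intermediate
28 | dilithium species of 27 (ring A lactone enolate and C16 alkoxide) | C=C1[C@@]2(C)C[C@H]3[C@]4(C)CC=C(O[Li])OC(C)(C)[C@H]4CC[C@]3(C)[C@@]13C(=O)O[C@@H](C)[C@@]3(O[Li])C2 | intermediate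
29 | 2-(phenylselanyl) lactone (C2 epimers) | C=C1[C@@]2(C)C[C@H]3[C@]4(C)CC([Se]c5ccccc5)C(=O)OC(C)(C)[C@H]4CC[C@]3(C)[C@@]13C(=O)O[C@@H](C)[C@@]3(O)C2 | intermediate
30 | selenoxide of 29 | C=C1[C@@]2(C)C[C@H]3[C@]4(C)CC([Se](=O)c5ccccc5)C(=O)OC(C)(C)[C@H]4CC[C@]3(C)[C@@]13C(=O)O[C@@H](C)[C@@]3(O)C2 | intermediate
31 | target | C=C1[C@@]2(C)C[C@H]3[C@]4(C)C=CC(=O)OC(C)(C)[C@H]4CC[C@]3(C)[C@@]13C(=O)O[C@@H](C)[C@@]3(O)C2 | target

Total step count: 21. Longest linear sequence: 18 steps (steps 1–6 and 10–21 from (S)-carvone).

Steps most likely to fail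

Step 17 (ring closure at the hindered ketone). The allylsamarium intermediate may be protonated or coupled before it reaches the C9 carbonyl, or it may add to the C18 lactone carbonyl in a six-membered closure. The C9 alkoxide may also transacylate onto C18 before it is trapped. The fallback replaces the reductively formed organometallic by an allylsilane and a Lewis acid; it sets out from 20 and returns at 24. Indium-mediated Barbier allylation of the C16 ketone of 20 with 3-iodo-2-[(trimethylsilyl)methyl]prop-1-ene (In, DMF) should give the C16 alcohol with a 2-[(trimethylsilyl)methyl]allyl group F3. BF3·OEt2-promoted intramolecular Hosomi–Sakurai addition of the allylsilane to the C9 ketone uses a nucleophile that does not attack lactones and should close the same seven-membered ring as the cycloheptane-1,4-diol F4. Selective silylation of the less hindered C16 hydroxyl (Me3SiOTf, 2,6-lutidine) should give the C16 mono silyl ether F5. KN(SiMe3)2 followed by methyl chlorooxoacetate should then convert its C9 hydroxyl into oxalate 24.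

Step 13 (Claisen rearrangement to two adjacent quaternary centres). The rearrangement may stop at an unfavourable equilibrium, because enone, enyne and vinylogous ester conjugation are lost and two adjacent quaternary carbons are formed. The tetronate may instead be lost by thermal elimination, or the reaction may take place on the tetronate face syn to the C17 methyl. The fallback rearranges at the alcohol oxidation level; it sets out from 18 and returns at 19. Luche reduction (NaBH4, CeCl3·7H2O, MeOH) of the C9 ketone should give the C9 allylic alcohol F1, whose allyl unit is no longer part of an enone. Its Claisen rearrangement should then run at lower temperature to the rearranged C9 alcohol F2, and Dess–Martin oxidation returns 19.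

Step 20 (hydrogen-atom-transfer enyne cyclization). The tertiary C12 radical may be reduced before it closes the ring, hydrogen atom transfer to the alkyne may compete, or the new C13 methylene may be reduced further. The fallback generates the same radical without a metal hydride present; it sets out from 25 and returns at 27. Mukaiyama hydration (Co(acac)2, PhSiH3, O2, i-PrOH) of the C12 methylene of 25 should give the C12 tertiary alcohol F6. Acylation with methyl chlorooxoacetate (4-(dimethylamino)pyridine, pyridine) should give the C12 methyl oxalate F7. Bu3SnH with 2,2′-azobis(2-methylpropanenitrile) in toluene at 110 °C should form the C12 radical, whose 5-exo-dig closure onto the silylalkyne gives the bis-silylated vinylsilane F8. CF3CO2H then removes both silyl groups to give 27.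

Further compounds
F1 | step 13 | C9 allylic alcohol of 18 (C9 epimers) | OC1C(C)=C[C@@H](OC3=C(C#C[Si](C)(C)C)C(=O)O[C@H]3C)[C@H]2[C@@]1(C)CCC(=O)OC2(C)C
F2 | step 13 | rearranged C9 alcohol (C8-linked 3-alkynylfuran-2,4-dione, C6=C7, C9 epimers) | C[C@]1([C@]2(C#C[Si](C)(C)C)C(=O)O[C@@H](C)C2=O)C=C[C@H]3[C@@](C)(CCC(=O)OC3(C)C)C1O
F3 | step 17 | C16 alcohol with 2-[(trimethylsilyl)methyl]allyl group | C[C@]1([C@]2(C#C[Si](C)(C)C)C(=O)O[C@@H](C)[C@@]2(O)CC(=C)C[Si](C)(C)C)CC[C@H]3[C@@](C)(CCC(=O)OC3(C)C)C1=O
F4 | step 17 | cycloheptane-1,4-diol (C9 and C16 hydroxyls, methylene on C12) | C[C@]12[C@]3(C#C[Si](C)(C)C)C(=O)O[C@@H](C)[C@@]3(O)CC(=C)C[C@]2(O)[C@]4(C)CCC(=O)OC(C)(C)[C@H]4CC1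
F5 | step 17 | C16 mono silyl ether of F4 | C[C@]12[C@]3(C#C[Si](C)(C)C)C(=O)O[C@@H](C)[C@@]3(O[Si](C)(C)C)CC(=C)C[C@]2(O)[C@]4(C)CCC(=O)OC(C)(C)[C@H]4CC1
F6 | step 20 | C12 tertiary alcohol (C12 epimers) | C[C@]12[C@]3(C#C[Si](C)(C)C)C(=O)O[C@@H](C)[C@@]3(O[Si](C)(C)C)CC(C)(O)C[C@H]2[C@]4(C)CCC(=O)OC(C)(C)[C@H]4CC1
F7 | step 20 | C12 methyl oxalate (C12 epimers) | C[C@]12[C@]3(C#C[Si](C)(C)C)C(=O)O[C@@H](C)[C@@]3(O[Si](C)(C)C)CC(C)(OC(=O)C(=O)OC)C[C@H]2[C@]4(C)CCC(=O)OC(C)(C)[C@H]4CC1
F8 | step 20 | bis-silylated vinylsilane (C19 trimethylsilyl, C16 silyl ether, alkene geometry open) | C[Si](C)(C)C=C1[C@@]2(C)C[C@H]3[C@]4(C)CCC(=O)OC(C)(C)[C@H]4CC[C@]3(C)[C@@]13C(=O)O[C@@H](C)[C@@]3(O[Si](C)(C)C)C2
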